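**Retrosynthetic overview**
1. Target 30 ⇐ silyl ether 29 ⇐ ketone 24 + acid 28 by a direct allylic C6–H acyloxylation (the proposed new palladium step; sets C6 and installs the enoate).
2. 24 ⇐ isoxazoline ester 21 (N–O cleavage unmasks the C2 ketone and the C1′ carbinol) ⇐ alcohol 19 by Mitsunobu inversion with (R)-2-methylbutanoic acid 20.
3. 19 (ring B plus a temporary isoxazoline ring) ⇐ oxime 16 by intramolecular nitrile oxide cycloaddition onto a (Z)-propenyl group (C2–C3 bond; C3 and C1′ stereocentres).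
4. 16 ⇐ (S)-cryptone 5 by (Z)-propenyl cuprate addition/aldol with 2,2-dimethoxyacetaldehyde (C3a, C7a, C1), then Wittig methylenation; 5 ⇐ 3-methylbutanal + methyl vinyl ketone (organocatalytic Michael addition, aldol condensation).
5. Ring order: ring A (cyclohexane) first, ring B (cyclopentane) second, formed together with the isoxazoline ring that is opened late.

Assumption: 6, 7 (dried from its commercial aqueous solution) and 20 are bought; bicyclic compounds carry the target's hydrindane locants (C1 acyloxy carbon, C2 ketone carbon, C3, C3a, C4 isopropyl carbon, C5, C6, C7 methylidene carbon, C7a; C1′ side-chain carbinol carbon).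

**Step 1**
Reactants: 1 3-methylbutanal; 2 but-3-en-2-one (methyl vinyl ketone)
Product: 3 (2S)-5-oxo-2-(propan-2-yl)hexanal
Conditions: (S)-2-[methoxy(diphenyl)methyl]pyrrolidine (5 mol %), ethyl 3,4-dihydroxybenzoate (20 mol %), neat, 4 °C, 36 h
Reagents that add atoms: none
Why: Enamine-catalysed Michael addition in which the E-enamine of 1 is attacked by the enone on the face remote from the diphenyl(methoxy)methyl group, setting the 2S centre (later C4).

**Step 2**
Reactants: 3 (2S)-5-oxo-2-(propan-2-yl)hexanal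
Product: 5 (S)-cryptone [(4S)-4-(propan-2-yl)cyclohex-2-en-1-one], via hydroxy ketone 4 (not isolated)
Conditions: 0.1 M aq. KOH, n-Bu4NOH (cat.), Et2O–THF, reflux
Reagents that add atoms: none
Why: Intramolecular aldol condensation (methyl ketone enolate onto the aldehyde, then E1cB dehydration) closes ring A faster than the hindered α-branched aldehyde enolises, so the stereocentre is carried into 5 as 4S.

**Step 3**
Reactants: 5 (S)-cryptone; 6 (1Z)-1-bromoprop-1-ene; 7 2,2-dimethoxyacetaldehyde
Product: 12 (2S,3S,4S)-2-[(1R)-1-hydroxy-2,2-dimethoxyethyl]-4-(propan-2-yl)-3-[(1Z)-prop-1-en-1-yl]cyclohexan-1-one, via (Z)-prop-1-enyllithium 8 (not isolated), via lithium dipropenylcuprate 9 (not isolated), via lithium enolate 10 (not isolated), via chlorozinc enolate 11 (not isolated)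
Conditions: 6 (2.4 equiv), t-BuLi (4.8 equiv), Et2O, −78 °C; CuI (copper iodide, 1.2 equiv), −40 °C; 5, −78 °C; ZnCl2 (THF), −78 °C; 7 (2 equiv), −78 °C; aq. NH4Cl
Reagents that add atoms: none
Why: Cuprate 1,4-addition occurs anti to the C4 isopropyl group, and the zinc enolate then undergoes a Zimmerman–Traxler aldol anti to the new C3 substituent, the cyclic E-enolate giving the anti carbinol (1′R), in a three-component conjugate addition–aldol coupling that leaves ring A all-trans and all-equatorial.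

**Step 4**
Reactants: 12 aldol adduct
Product: 13 (2S,3S,4S)-2-[(1R)-2,2-dimethoxy-1-(triethylsilyloxy)ethyl]-4-(propan-2-yl)-3-[(1Z)-prop-1-en-1-yl]cyclohexan-1-one
Conditions: TESCl, imidazole, DMF, 0 °C → rt
Reagents that add atoms: chlorotriethylsilane, CC[Si](Cl)(CC)CC
Why: Silyl ether formation at the only hydroxyl blocks retro-aldol cleavage in the basic olefination that follows and touches no stereocentre.

**Step 5**
Reactants: 13 silyl ether ketone
Product: 14 triethyl{(1R)-2,2-dimethoxy-1-[(1R,2S,3S)-6-methylidene-3-(propan-2-yl)-2-[(1Z)-prop-1-en-1-yl]cyclohexyl]ethoxy}silane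
Conditions: Ph3PCH3Br, KOt-Bu, toluene, 0 → 60 °C
Reagents that add atoms: methyltriphenylphosphonium bromide, C[P+](c1ccccc1)(c1ccccc1)c1ccccc1.[Br-]
Why: Wittig methylenation of the only ketone installs the C7 methylidene group, and the adjacent α-centre already sits in its thermodynamically preferred equatorial arrangement, so it is not scrambled.

**Step 6**
Reactants: 14 methylidene acetal
Product: 16 (2R)-2-hydroxy-2-[(1R,2S,3S)-6-methylidene-3-(propan-2-yl)-2-[(1Z)-prop-1-en-1-yl]cyclohexyl]acetaldehyde oxime, via hydroxy acetal 15 (not isolated)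
Conditions: NH2OH·HCl (4 equiv), 1 M aq. HCl–THF (1:4), 40 °C
Reagents that add atoms: hydroxylamine hydrochloride, NO.Cl
Why: Under mild acid the triethylsilyl ether is hydrolysed and the acetal ionises to an oxocarbenium ion that hydroxylamine intercepts (transoximation), so the oxime forms without a free aldehyde accumulating and without touching a stereocentre.

**Step 7**
Reactants: 16 oxime
Product: 19 isoxazoline alcohol (1R,3R,3aS,4S,7aR,1′R), via hydroximoyl chloride 17 (not isolated), via nitrile oxide 18 (not isolated)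
Conditions: NCS, DMF, rt; then Et3N (slow addition), CH2Cl2, 0 °C → rt, 0.01 M
Reagents that add atoms: none
Why: Intramolecular nitrile oxide–alkene 1,3-dipolar cycloaddition closes ring B between the two equatorial arms (trans ring fusion already fixed); the short tether forces attack on the alkene face syn to C7a while allylic 1,3-strain of the (Z)-propenyl group holds H-3a in the alkene plane, so C1′ ends cis to H-3a (3R), and suprafacial addition to the Z-alkene gives the 1′R centre (the syn-aldol relationship of the target).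

**Step 8**
Reactants: 19 isoxazoline alcohol; 20 (2R)-2-methylbutanoic acid
Product: 21 isoxazoline ester (1S,3R,3aS,4S,7aR,1′R)
Conditions: PPh3, DIAD, toluene, 0 °C → rt
Reagents that add atoms: none
Why: Mitsunobu esterification displaces the activated 1β-hydroxyl (cis to H-7a) by the carboxylate in an SN2 step at a carbon activated by the adjacent C=N, inverting C1 to the required 1S ester without enolising the acid's own stereocentre.

**Step 9**
Reactants: 21 isoxazoline ester
Product: 23 (1S,3S,3aS,4S,7aR)-3-[(1R)-1-hydroxyethyl]-7-methylidene-2-oxo-4-(propan-2-yl)octahydro-1H-inden-1-yl (2R)-2-methylbutanoate, via hydroxy imine 22 (not isolated)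
Conditions: Mo(CO)6 (1.2 equiv), MeCN–H2O (10:1), 80 °C
Reagents that add atoms: water, O
Why: Reductive N–O cleavage of the 2-isoxazoline by Mo(CO)6 and hydrolysis of the β-hydroxy imine unmask the β-hydroxy ketone without reducing the alkene or the ester and without changing any stereocentre.

**Step 10**
Reactants: 23 hydroxy ketone
Product: 24 (1S,3S,3aS,4S,7aR)-7-methylidene-2-oxo-4-(propan-2-yl)-3-[(1R)-1-(triethylsilyloxy)ethyl]octahydro-1H-inden-1-yl (2R)-2-methylbutanoate
Conditions: TESCl, imidazole, DMF, 0 °C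
Reagents that add atoms: chlorotriethylsilane, CC[Si](Cl)(CC)CC
Why: Silyl ether formation protects the only free hydroxyl under conditions too mild to enolise the α-acyloxy ketone, so that the C6 oxidation and its known fallback cannot touch C1′.

**Step 11**
Reactants: 25 ethyl but-2-ynoate
Product: 27 ethyl (2E)-3-methylpent-2-enoate, via alkenylcuprate 26 (not isolated)
Conditions: EtMgBr (2 equiv), CuI (copper iodide, 1 equiv), THF, −40 °C; 25, −78 °C; aq. NH4Cl–MeOH, −78 °C
Reagents that add atoms: ethylmagnesium bromide, CC[Mg]Br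
Why: syn-Carbocupration of the ynoate places ethyl and copper cis, and protonation at −78 °C with retention gives the E-enoate (ethyl trans to the ester).

**Step 12**
Reactants: 27 ethyl (2E)-3-methylpent-2-enoate
Product: 28 (2E)-3-methylpent-2-enoic acid
Conditions: LiOH, THF–MeOH–H2O, rt; then 1 M HCl
Reagents that add atoms: lithium hydroxide, [Li+].[OH-]
Why: Saponification by acyl–oxygen cleavage does not touch the trisubstituted alkene, so the E geometry is kept.

**Step 13**
Reactants: 24 silyl ether ketone; 28 (2E)-3-methylpent-2-enoic acid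
Product: 29 (1S,3S,3aS,4S,6R,7aR)-7-methylidene-1-{[(2R)-2-methylbutanoyl]oxy}-2-oxo-4-(propan-2-yl)-3-[(1R)-1-(triethylsilyloxy)ethyl]octahydro-1H-inden-6-yl (2E)-3-methylpent-2-enoate
Conditions: Pd(OAc)2 (10 mol %, pre-stirred with 28 to exchange acetate), 1,2-bis(phenylsulfinyl)ethane (10 mol %), 28 (3 equiv), 1,4-benzoquinone (2 equiv), 1,4-dioxane, 45 °C, 48 h, no base
Reagents that add atoms: none
Why: Proposed new method: the divalent palladium complex Pd(O2CR)2/bis-sulfoxide (RCO2H = 28) should cleave the only accessible π-aligned allylic C–H bond of the exocyclic alkene, the axial β-H at C6 (the tertiary H-7a is shielded by C1 and C3a), giving an (η3-allyl)Pd(O2CR) species on the β-face; run base-free so that the carboxylate stays on the metal, benzoquinone binding should trigger inner-sphere C–O reductive elimination at the more substituted ring terminus, so the ester enters cis to palladium, axially at C6 (6R), with the C7 methylidene kept and the E-enoic acid never activated as an acyl donor, while zerovalent palladium is reoxidised by the quinone; the closest known reaction type is the Pd(OAc)2/bis-sulfoxide/benzoquinone allylic C–H acetoxylation of terminal alkenes to branched acetates (and the related linear C–H esterification with complex acids), not yet shown for exocyclic 1,1-disubstituted alkenes.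

**Step 14**
Reactants: 29 silyl-protected diester
Product: 30 target CNP0224363.2
Conditions: HF·pyridine, THF–pyridine, 0 °C
Reagents that add atoms: none
Why: Fluoride-mediated desilylation frees the C1′ hydroxyl under buffered conditions that leave both esters, the exocyclic alkene and the epimerisable C1 and C3 centres untouched.

**Compound list**
1 | 3-methylbutanal | CC(C)CC=O | starting material
2 | but-3-en-2-one (methyl vinyl ketone) | CC(=O)C=C | starting material
3 | (2S)-5-oxo-2-(propan-2-yl)hexanal | O=C[C@H](C(C)C)CCC(C)=O | intermediate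
4 | (4S)-3-hydroxy-4-(propan-2-yl)cyclohexan-1-one (both C3 epimers) | O=C1CC(O)[C@H](C(C)C)CC1 | intermediate
5 | (S)-cryptone, (4S)-4-(propan-2-yl)cyclohex-2-en-1-one | O=C1C=C[C@H](C(C)C)CC1 | intermediate
6 | (1Z)-1-bromoprop-1-ene | C/C=C\Br | starting material
7 | 2,2-dimethoxyacetaldehyde | COC(OC)C=O | starting material
8 | (1Z)-prop-1-en-1-yllithium | C/C=C\[Li] | intermediate
9 | lithium bis[(1Z)-prop-1-en-1-yl]cuprate, LiCu(CH=CHCH3)2 | C/C=C\[Cu-]/C=C\C.[Li+] | intermediate
10 | lithium (3S,4S)-4-(propan-2-yl)-3-[(1Z)-prop-1-en-1-yl]cyclohex-1-en-1-olate | [Li]OC1=C[C@@H](/C=C\C)[C@H](C(C)C)CC1 | intermediate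
11 | chlorozinc (3S,4S)-4-(propan-2-yl)-3-[(1Z)-prop-1-en-1-yl]cyclohex-1-en-1-olate | Cl[Zn]OC1=C[C@@H](/C=C\C)[C@H](C(C)C)CC1 | intermediate
12 | (2S,3S,4S)-2-[(1R)-1-hydroxy-2,2-dimethoxyethyl]-4-(propan-2-yl)-3-[(1Z)-prop-1-en-1-yl]cyclohexan-1-one | O=C1[C@H]([C@@H](O)C(OC)OC)[C@@H](/C=C\C)[C@H](C(C)C)CC1 | intermediate
13 | (2S,3S,4S)-2-[(1R)-2,2-dimethoxy-1-(triethylsilyloxy)ethyl]-4-(propan-2-yl)-3-[(1Z)-prop-1-en-1-yl]cyclohexan-1-one | O=C1[C@H]([C@@H](O[Si](CC)(CC)CC)C(OC)OC)[C@@H](/C=C\C)[C@H](C(C)C)CC1 | intermediate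
14 | triethyl{(1R)-2,2-dimethoxy-1-[(1R,2S,3S)-6-methylidene-3-(propan-2-yl)-2-[(1Z)-prop-1-en-1-yl]cyclohexyl]ethoxy}silane | C=C1[C@H]([C@@H](O[Si](CC)(CC)CC)C(OC)OC)[C@@H](/C=C\C)[C@H](C(C)C)CC1 | intermediate
15 | (1R)-2,2-dimethoxy-1-[(1R,2S,3S)-6-methylidene-3-(propan-2-yl)-2-[(1Z)-prop-1-en-1-yl]cyclohexyl]ethan-1-ol | C=C1[C@H]([C@@H](O)C(OC)OC)[C@@H](/C=C\C)[C@H](C(C)C)CC1 | intermediate
16 | (2R)-2-hydroxy-2-[(1R,2S,3S)-6-methylidene-3-(propan-2-yl)-2-[(1Z)-prop-1-en-1-yl]cyclohexyl]acetaldehyde oxime (C=N isomers) | C=C1[C@H]([C@@H](O)C=NO)[C@@H](/C=C\C)[C@H](C(C)C)CC1 | intermediate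
17 | (2R)-N,2-dihydroxy-2-[(1R,2S,3S)-6-methylidene-3-(propan-2-yl)-2-[(1Z)-prop-1-en-1-yl]cyclohexyl]ethanimidoyl chloride | C=C1[C@H]([C@@H](O)C(Cl)=NO)[C@@H](/C=C\C)[C@H](C(C)C)CC1 | intermediate
18 | (2R)-2-hydroxy-2-[(1R,2S,3S)-6-methylidene-3-(propan-2-yl)-2-[(1Z)-prop-1-en-1-yl]cyclohexyl]acetonitrile N-oxide | C=C1[C@H]([C@@H](O)C#[N+][O-])[C@@H](/C=C\C)[C@H](C(C)C)CC1 | intermediate
19 | isoxazoline alcohol: trans-fused hydrindane (1R,3R,3aS,4S,7aR) with 1-OH cis to H-7a, 4-isopropyl, 7-methylidene; C2 is the C=N carbon of a 4,5-dihydroisoxazole ring C2=N–O–C1′(H)(CH3)–C3, (1′R), C1′ cis to H-3a | C=C1[C@H]2[C@@H]([C@H]3[C@@H](C)ON=C3[C@@H]2O)[C@H](C(C)C)CC1 | intermediate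
20 | (2R)-2-methylbutanoic acid | CC[C@@H](C)C(=O)O | starting material
21 | isoxazoline ester: as 19 but C1 inverted (1S,3R,3aS,4S,7aR,1′R), C1 carrying the (2R)-2-methylbutanoyloxy group trans to H-7a | C=C1[C@H]2[C@@H]([C@H]3[C@@H](C)ON=C3[C@H]2OC(=O)[C@H](C)CC)[C@H](C(C)C)CC1 | intermediate
22 | (1S,3R,3aS,4S,7aR)-3-[(1R)-1-hydroxyethyl]-2-imino-7-methylidene-4-(propan-2-yl)octahydro-1H-inden-1-yl (2R)-2-methylbutanoate | C=C1[C@H]2[C@@H]([C@@H]([C@@H](C)O)C(=N)[C@H]2OC(=O)[C@H](C)CC)[C@H](C(C)C)CC1 | intermediate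
23 | (1S,3S,3aS,4S,7aR)-3-[(1R)-1-hydroxyethyl]-7-methylidene-2-oxo-4-(propan-2-yl)octahydro-1H-inden-1-yl (2R)-2-methylbutanoate | C=C1[C@H]2[C@@H]([C@@H]([C@@H](C)O)C(=O)[C@H]2OC(=O)[C@H](C)CC)[C@H](C(C)C)CC1 | intermediate
24 | (1S,3S,3aS,4S,7aR)-7-methylidene-2-oxo-4-(propan-2-yl)-3-[(1R)-1-(triethylsilyloxy)ethyl]octahydro-1H-inden-1-yl (2R)-2-methylbutanoate | C=C1[C@H]2[C@@H]([C@@H]([C@@H](C)O[Si](CC)(CC)CC)C(=O)[C@H]2OC(=O)[C@H](C)CC)[C@H](C(C)C)CC1 | intermediate
25 | ethyl but-2-ynoate | CC#CC(=O)OCC | starting material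
26 | bromomagnesium ethyl[(1Z)-1-(ethoxycarbonyl)-2-methylbut-1-en-1-yl]cuprate | CCOC(=O)/C([Cu-]CC)=C(\C)CC.[Mg+]Br | intermediate
27 | ethyl (2E)-3-methylpent-2-enoate | CCOC(=O)/C=C(\C)CC | intermediate
28 | (2E)-3-methylpent-2-enoic acid | OC(=O)/C=C(\C)CC | intermediate
29 | (1S,3S,3aS,4S,6R,7aR)-7-methylidene-1-{[(2R)-2-methylbutanoyl]oxy}-2-oxo-4-(propan-2-yl)-3-[(1R)-1-(triethylsilyloxy)ethyl]octahydro-1H-inden-6-yl (2E)-3-methylpent-2-enoate | C=C1[C@H]2[C@@H]([C@@H]([C@@H](C)O[Si](CC)(CC)CC)C(=O)[C@H]2OC(=O)[C@H](C)CC)[C@H](C(C)C)C[C@H]1OC(=O)/C=C(\C)CC | intermediate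
30 | CNP0224363.2, (1S,3S,3aS,4S,6R,7aR)-3-[(1R)-1-hydroxyethyl]-7-methylidene-1-{[(2R)-2-methylbutanoyl]oxy}-2-oxo-4-(propan-2-yl)octahydro-1H-inden-6-yl (2E)-3-methylpent-2-enoate | C=C1[C@H]2[C@@H]([C@@H]([C@@H](C)O)C(=O)[C@H]2OC(=O)[C@H](C)CC)[C@H](C(C)C)C[C@H]1OC(=O)/C=C(\C)CC | target

**Step count and risks**
Total step count: 14. Longest linear sequence: 12 steps (steps 1–10, 13, 14, from 3-methylbutanal and methyl vinyl ketone); steps 11–12 make acid 28 on a two-step side branch.

Three steps most likely to fail: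

Step 13 (the proposed new C–H acyloxylation). The carboxylate may attack the CH2 terminus of the allyl intermediate (primary ester, endocyclic alkene), may attack from outside to give the equatorial 6S ester, or the alkene may isomerise. The fallback uses two known reactions and sets out from 24: SeO2 (0.5 equiv)/t-BuOOH in CH2Cl2 at rt gives, by ene reaction and [2,3]-sigmatropic shift at the ring CH2, the axial allylic alcohol (1S,3S,3aS,4S,6R,7aR)-6-hydroxy-7-methylidene-2-oxo-4-(propan-2-yl)-3-[(1R)-1-(triethylsilyloxy)ethyl]octahydro-1H-inden-1-yl (2R)-2-methylbutanoate F1. Carbodiimide esterification of F1 with 28 (DCC, DMAP, CH2Cl2, 0 °C, kept cold to avoid deconjugation of the enoate) comes back to the route at 29.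

Step 8 (Mitsunobu inversion at a hindered carbinol with a weakly acidic aliphatic acid). Elimination or no reaction are the likely failures. The fallback sets out from 19 and separates activation from displacement: Tf2O, pyridine, CH2Cl2, −30 °C gives the isoxazoline triflate F2; caesium (R)-2-methylbutanoate (from 20 and Cs2CO3) with 18-crown-6 in toluene at rt displaces the triflate with SN2 inversion and comes back to the route at 21.

Step 3 (one-pot conjugate addition–aldol). The carbinol centre may form with poor anti selectivity, and the later Mitsunobu inversion depends on the anti (1′R) isomer. The fallback sets out from 5 and makes the aldol a separate boron-mediated step: cuprate 9 is added to 5 in the presence of Me3SiCl/Et3N (−78 °C) and the trimethylsilyl enol ether F3 is isolated. Silicon–boron exchange with n-Bu2BOTf (CH2Cl2, 0 °C) gives the dibutylboron enolate F4. Addition of 7 at −78 °C through the tight boron Zimmerman–Traxler transition state gives the anti aldol, and H2O2/pH 7 work-up comes back to the route at 12.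

Further compounds
F1 | step 13 | (1S,3S,3aS,4S,6R,7aR)-6-hydroxy-7-methylidene-2-oxo-4-(propan-2-yl)-3-[(1R)-1-(triethylsilyloxy)ethyl]octahydro-1H-inden-1-yl (2R)-2-methylbutanoate | C=C1[C@H]2[C@@H]([C@@H]([C@@H](C)O[Si](CC)(CC)CC)C(=O)[C@H]2OC(=O)[C@H](C)CC)[C@H](C(C)C)C[C@H]1O
F2 | step 8 | trifluoromethanesulfonate of isoxazoline alcohol 19 (1R,3R,3aS,4S,7aR,1′R; triflate on C1, cis to H-7a) | C=C1[C@H]2[C@@H]([C@H]3[C@@H](C)ON=C3[C@@H]2OS(=O)(=O)C(F)(F)F)[C@H](C(C)C)CC1
F3 | step 3 | trimethyl({(3S,4S)-4-(propan-2-yl)-3-[(1Z)-prop-1-en-1-yl]cyclohex-1-en-1-yl}oxy)silane | C[Si](C)(C)OC1=C[C@@H](/C=C\C)[C@H](C(C)C)CC1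
F4 | step 3 | dibutyl({(3S,4S)-4-(propan-2-yl)-3-[(1Z)-prop-1-en-1-yl]cyclohex-1-en-1-yl}oxy)borane | CCCCB(CCCC)OC1=C[C@@H](/C=C\C)[C@H](C(C)C)CC1
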